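**Plan**
Atom labels: ten-membered ring C1 (hemiketal C)–C2–C3–C4 (methyl-bearing ether C)–C5=C6 (enol-lactone alkene)–C7–C8 (acyloxy CH)–C9–C10 (methyl CH); C11–C12(=O)–O–C6 completes the butenolide and C13 is the CH2OAc carbon.
Enabling feature: C1 and C6 are both carbonyl-level carbons facing each other across that ring, and the C4 oxygen is 1,4 to C1; a C1=C6 bond turns the ring into a 1(6)-octalin (rings A and B) holding all fifteen carbons of artemisinic acid.
Retrosynthetic cuts, in order: the C8–O ester; the C13–O and C8–O bonds (allylic C–H); the O–C12 enol-lactone bond; then the C1–O(C4) ether bond and both C=O bonds at C1 and C6, rejoined as the C1=C6 alkene of a 4-hydroxy dienoic acid.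
Forward: the decalin comes from the chiral pool; ozonolysis uncovers the ten-membered ring and the oxolane closes in the same step; the butenolide closes next; C8 and C13 are then oxygenated; the side chain (Wittig) is attached last.
Stereochemistry: C10 from artemisinic acid; C4 by a suprafacial ene reaction that uses H-6; C1 from C4 through the bridge; C5=C6 geometry by the ring; C8 by oxazaborolidine-controlled reduction; side-chain alkene by the stabilised ylide.

Key step: step 7

Remark: amorphane atom numbers are kept throughout; the C7=C11 geometry of the dienoate and keto-acid intermediates is not controlled and is written without a descriptor, because the lactonisation step is designed to take both isomers to the same lactone.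

**Route**

Step 1
Reactants: 1 artemisinic acid
Product: 2 2-(trimethylsilyl)ethyl artemisinate
Conditions: Me3SiCH2CH2OH, DCC, DMAP (cat.), CH2Cl2, 0 °C → rt
Reagents that add atoms: 2-(trimethylsilyl)ethanol, C[Si](C)(C)CCO
Why: Steglich esterification masks the acid as an ester that later falls to fluoride without acid or base, and no stereocentre is touched.

Step 2
Reactants: 2 2-(trimethylsilyl)ethyl artemisinate
Product: 4 2-(trimethylsilyl)ethyl (1S,4R,7R,10R)-4-hydroxyamorpha-5,11(13)-dien-12-oate, via tertiary allylic hydroperoxide 3 (not isolated)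
Conditions: O2, hν (visible), tetraphenylporphyrin (cat.), CH2Cl2, −20 °C; then PPh3, −20 °C → rt
Reagents that add atoms: oxygen, O=O
Why: Schenck ene reaction: singlet oxygen attacks the trisubstituted C4=C5 alkene (the acrylate is inert) on the convex face, removes the cis allylic H-6 and delivers oxygen suprafacially to C4, so the new C4 stereocentre carries oxygen on the face of the former H-6; triphenylphosphine reduces the hydroperoxide.

Step 3
Reactants: 4 2-(trimethylsilyl)ethyl 4-hydroxyamorpha-5,11(13)-dien-12-oate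
Product: 5 2-(trimethylsilyl)ethyl (1S,4R,10R)-4-hydroxyamorpha-5,7(11)-dien-12-oate
Conditions: RuHCl(CO)(PPh3)3 (5 mol %), toluene, 80 °C
Reagents that add atoms: none
Why: Metal-hydride alkene isomerisation (ruthenium hydride addition to the acrylate, β-hydride elimination of the doubly allylic H-7) carries the skipped diene into the conjugated dienoate under neutral conditions that spare the tertiary allylic alcohol.

Step 4
Reactants: 5 2-(trimethylsilyl)ethyl 4-hydroxyamorpha-5,7(11)-dien-12-oate
Product: 7 tert-butyldimethylsilyl 2-(trimethylsilyl)ethyl ketene acetal of (1S,4R,10R)-4-hydroxyamorph-6-en-12-oic acid, via dilithium dienolate 6 (not isolated)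
Conditions: LiBH(s-Bu)3 (2.2 equiv), THF, −78 → −40 °C; then t-BuMe2SiCl, DMPU, −78 °C → rt; water work-up
Reagents that add atoms: tert-butyldimethylsilyl chloride, CC(C)(C)[Si](C)(C)Cl
Why: Conjugate 1,6-reduction with enolate silylation: the β-carbon C7 is fully substituted, so hydride should enter at the δ-carbon C5, and the C6=C7 dienolate is trapped on oxygen; the first equivalent of hydride is consumed by the hydroxyl group.

Step 5
Reactants: 7 silyl ketene acetal
Product: 8 2-(trimethylsilyl)ethyl (4R,10R)-4-hydroxyamorpha-1(6),7(11)-dien-12-oate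
Conditions: DDQ (1.1 equiv), 2,6-lutidine, CH2Cl2, −78 → 0 °C
Reagents that add atoms: none
Why: Quinone dehydrogenation of a silyl dienol ether (as in the conversion of steroidal dienol ethers into 4,6-dienones): DDQ should remove the tertiary allylic H-1 as hydride in preference to the C5 hydrogens next to the oxygenated quaternary C4, and loss of silicon gives the 1(6),7(11)-dienoate with C10 untouched.

Step 6
Reactants: 8 2-(trimethylsilyl)ethyl 4-hydroxyamorpha-1(6),7(11)-dien-12-oate
Product: 9 (4R,10R)-4-hydroxyamorpha-1(6),7(11)-dien-12-oic acid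
Conditions: Bu4NF (3 equiv), THF, 0 °C → rt; then dilute aq. HCl to pH 4
Reagents that add atoms: none
Why: Fluoride attacks silicon and the 2-silylethyl ester fragments to ethene and the carboxylate (β-elimination), a cleavage that does not need access to the hindered carbonyl group.

Step 7
Reactants: 9 4-hydroxyamorpha-1(6),7(11)-dien-12-oic acid
Product: 11 (1S,4R,10R)-1-hydroxy-1,4-epoxy-6-oxogermacr-7(11)-en-12-oic acid, via 1-hydroperoxy ketal 10 (not isolated)
Conditions: O3 (1.0 equiv, Sudan Red 7B end point), CH2Cl2, −78 °C; then Me2S, −78 °C → rt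
Reagents that add atoms: ozone, [O-][O+]=O
Why: Ozone adds as a 1,3-dipole to the electron-rich, tetra-alkyl C1=C6 alkene, and the primary ozonide cycloreverts to the C6 ketone and a carbonyl oxide at C1, the carbon remote from the electron-poor enoate. The closest known reactions are the ozonolysis of the ring-fusion alkene of 1(6)-octalins to cyclodecane-1,6-diones and the trapping of carbonyl oxides by a neighbouring hydroxyl group. The ten-membered ring is not closed but uncovered by cleaving the bond shared by rings A and B, whereas the oxolane closes by 5-exo-trig addition of the C4 hydroxyl to C1, giving hydroperoxy ketal 10, which dimethyl sulfide reduces to the hemiketal. The new C1 stereocentre is dictated by C4, because a one-atom oxygen bridge can span C1 and C4 of the ten-membered ring only in the cis sense. The step needs chemoselectivity for C1=C6 over C7=C11; this rests on deactivation of C7=C11 by the carboxyl group and is enforced by one equivalent of ozone to a dye end point at −78 °C.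

Step 8
Reactants: 11 1-hydroxy-1,4-epoxy-6-oxogermacr-7(11)-en-12-oic acid
Product: 13 (1S,4R,10R,5E)-1-hydroxy-1,4-epoxygermacra-5,7(11)-dien-12,6-olide, via mixed anhydride 12 (not isolated)
Conditions: 2,4,6-Cl3C6H2COCl, Et3N, THF, 0 °C; then DMAP, toluene, rt → 40 °C
Reagents that add atoms: none
Why: Enol lactonisation of a γ-keto acid: the activated carboxyl group acylates the oxygen of the C6 ketone with loss of H-5; the activated acyl unit should deconjugate reversibly by γ-deprotonation at C8, which frees rotation about C7–C11 so that both alkene isomers converge, and the ring allows the C5=C6 alkene only with C4 and C7 cis.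

Step 9
Reactants: 13 1-hydroxy-1,4-epoxygermacra-5,7(11)-dien-12,6-olide
Product: 14 1-O-tert-butyldimethylsilyl ether of 13
Conditions: t-BuMe2SiOSO2CF3, 2,6-lutidine, CH2Cl2, −78 → 0 °C
Reagents that add atoms: tert-butyldimethylsilyl trifluoromethanesulfonate, CC(C)(C)[Si](C)(C)OS(=O)(=O)C(F)(F)F
Why: O-Silylation of the tertiary hemiketal hydroxyl locks the oxolane, so that opening to the C1 ketone (with epimerisation at C10 or reduction at C1) is excluded in the following steps.

Step 10
Reactants: 14 silyl ketal
Product: 15 8-oxo derivative of 14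
Conditions: Rh2(C6H10NO)4 (dirhodium tetracaprolactamate, 1 mol %), t-BuOOH (70 % aq., 5 equiv), ClCH2CH2Cl, 40 °C
Reagents that add atoms: tert-butyl hydroperoxide, CC(C)(C)OO
Why: Radical allylic C–H oxidation with tert-butylperoxyl radicals, known for the γ-methylene group of α,β-unsaturated carbonyl compounds, should convert C8, the only allylic CH2 (C13 is a less reactive methyl group), into the ketone.

Step 11
Reactants: 15 8-oxo lactone
Product: 16 13-bromo-8-oxo lactone
Conditions: NBS, AIBN (cat.), PhCF3, 80 °C
Reagents that add atoms: N-bromosuccinimide, O=C1CCC(=O)N1Br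
Why: Wohl–Ziegler bromination: with C8 oxidised, the C13 methyl group carries the only allylic hydrogens and its radical is delocalised over the ene-dione, as in the bromination of α-methylbutenolides and methacrylates.

Step 12
Reactants: 16 13-bromo-8-oxo lactone
Product: 17 13-acetoxy-8-oxo lactone
Conditions: KOAc, 18-crown-6 (cat.), MeCN, 0 °C → rt
Reagents that add atoms: potassium acetate, CC(=O)[O-].[K+]
Why: SN2 displacement of the primary allylic bromide by acetate.

Step 13
Reactants: 17 13-acetoxy-8-oxo lactone
Product: 18 (8S)-13-acetoxy-8-hydroxy lactone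
Conditions: (R)-2-methyl-CBS-oxazaborolidine (0.5 equiv), BH3·SMe2, toluene, −40 °C; then MeOH
Reagents that add atoms: none
Why: Corey–Bakshi–Shibata reduction: the catalyst distinguishes the alkenyl side (C7) from the methylene side (C9) of the C8 ketone, and the (R)-catalyst is expected to deliver hydride to the face that gives the (8S)-alcohol (reagent control, with the (S)-catalyst as the alternative if the ring overrides), while lactone and acetate are left alone at low temperature.

Step 14
Reactants: 19 (tert-butyldimethylsilyloxy)acetaldehyde; 20 ethyl 2-(triphenylphosphoranylidene)propanoate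
Product: 21 ethyl (E)-4-(tert-butyldimethylsilyloxy)-2-methylbut-2-enoate
Conditions: CH2Cl2, rt
Reagents that add atoms: none
Why: Wittig olefination with a stabilised α-methyl ylide gives the (E)-trisubstituted enoate.

Step 15
Reactants: 21 ethyl (E)-4-(tert-butyldimethylsilyloxy)-2-methylbut-2-enoate
Product: 22 (E)-4-(tert-butyldimethylsilyloxy)-2-methylbut-2-enoic acid
Conditions: LiOH·H2O, THF/MeOH/H2O, 0 °C → rt; then cold dilute HCl to pH 4
Reagents that add atoms: lithium hydroxide, [Li+].[OH-]
Why: Saponification of the ethyl ester, which the primary silyl ether and the alkene geometry should survive.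

Step 16
Reactants: 18 (8S)-13-acetoxy-8-hydroxy lactone; 22 (E)-4-(tert-butyldimethylsilyloxy)-2-methylbut-2-enoic acid
Product: 24 bis-silylated target, via mixed anhydride 23 (not isolated)
Conditions: 22, 2,4,6-Cl3C6H2COCl, Et3N, THF, rt; then 18, DMAP, toluene, rt
Reagents that add atoms: none
Why: Yamaguchi esterification acylates the hindered secondary allylic C8 hydroxyl with retention of configuration.

Step 17
Reactants: 24 bis-silylated target
Product: 25 CNP0154520.1
Conditions: HF·pyridine, pyridine, THF, 0 °C → rt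
Reagents that add atoms: none
Why: Fluoride-mediated desilylation removes the primary silyl ether and the silyl ketal without touching the esters, the enol lactone or the allylic acetate.

**Compound list**
1 | artemisinic acid, (1S,6R,7R,10R)-amorpha-4,11(13)-dien-12-oic acid | C[C@@H]1CC[C@H]([C@@H]2[C@H]1CCC(=C2)C)C(=C)C(=O)O | starting material
2 | 2-(trimethylsilyl)ethyl artemisinate | C[C@@H]1CC[C@H]([C@@H]2[C@H]1CCC(=C2)C)C(=C)C(=O)OCC[Si](C)(C)C | intermediate
3 | 2-(trimethylsilyl)ethyl (1S,4R,7R,10R)-4-hydroperoxyamorpha-5,11(13)-dien-12-oate | C=C(C(=O)OCC[Si](C)(C)C)[C@@H]1CC[C@@H](C)[C@@H]2CC[C@@](C)(OO)C=C12 | intermediate (not isolated)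
4 | 2-(trimethylsilyl)ethyl (1S,4R,7R,10R)-4-hydroxyamorpha-5,11(13)-dien-12-oate (4-OH cis to H-1 and to the C10 methyl) | C=C(C(=O)OCC[Si](C)(C)C)[C@@H]1CC[C@@H](C)[C@@H]2CC[C@@](C)(O)C=C12 | intermediate
5 | 2-(trimethylsilyl)ethyl (1S,4R,10R)-4-hydroxyamorpha-5,7(11)-dien-12-oate | CC(C(=O)OCC[Si](C)(C)C)=C1CC[C@@H](C)[C@@H]2CC[C@@](C)(O)C=C12 | intermediate
6 | dilithium salt (C4 alkoxide and C6=C7 ester dienolate) formed from 5 by hydride addition at C5 | [Li+].[Li+].CC(C1=C2C[C@](C)([O-])CC[C@H]2[C@H](C)CC1)=C([O-])OCC[Si](C)(C)C | intermediate (not isolated)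
7 | tert-butyldimethylsilyl 2-(trimethylsilyl)ethyl ketene acetal of (1S,4R,10R)-4-hydroxyamorph-6-en-12-oic acid | CC(C1=C2C[C@](C)(O)CC[C@H]2[C@H](C)CC1)=C(O[Si](C)(C)C(C)(C)C)OCC[Si](C)(C)C | intermediate
8 | 2-(trimethylsilyl)ethyl (4R,10R)-4-hydroxyamorpha-1(6),7(11)-dien-12-oate | CC(C(=O)OCC[Si](C)(C)C)=C1CC[C@@H](C)C2=C1C[C@](C)(O)CC2 | intermediate
9 | (4R,10R)-4-hydroxyamorpha-1(6),7(11)-dien-12-oic acid | CC(C(=O)O)=C1CC[C@@H](C)C2=C1C[C@](C)(O)CC2 | intermediate
10 | 1-hydroperoxy-1,4-epoxy-6-oxogermacr-7(11)-en-12-oic acid (hydroperoxy ketal) | CC(C(=O)O)=C1CC[C@@H](C)[C@]2(OO)CC[C@](C)(CC1=O)O2 | intermediate (not isolated)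
11 | (1S,4R,10R)-1-hydroxy-1,4-epoxy-6-oxogermacr-7(11)-en-12-oic acid | CC(C(=O)O)=C1CC[C@@H](C)[C@]2(O)CC[C@](C)(CC1=O)O2 | intermediate
12 | mixed anhydride of 11 with 2,4,6-trichlorobenzoic acid | CC(C(=O)OC(=O)c1c(Cl)cc(Cl)cc1Cl)=C1CC[C@@H](C)[C@]2(O)CC[C@](C)(CC1=O)O2 | intermediate (not isolated)
13 | (1S,4R,10R,5E)-1-hydroxy-1,4-epoxygermacra-5,7(11)-dien-12,6-olide | CC1=C2/C(=C\[C@@]3(C)CC[C@](O)(O3)[C@H](C)CC2)OC1=O | intermediate
14 | 1-O-tert-butyldimethylsilyl ether of 13 (configuration as in 13) | CC1=C2/C(=C\[C@@]3(C)CC[C@](O[Si](C)(C)C(C)(C)C)(O3)[C@H](C)CC2)OC1=O | intermediate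
15 | 8-oxo derivative of 14 | CC1=C2/C(=C\[C@@]3(C)CC[C@](O[Si](C)(C)C(C)(C)C)(O3)[C@H](C)CC2=O)OC1=O | intermediate
16 | 13-bromo-8-oxo derivative of 14 | BrCC1=C2/C(=C\[C@@]3(C)CC[C@](O[Si](C)(C)C(C)(C)C)(O3)[C@H](C)CC2=O)OC1=O | intermediate
17 | 13-acetoxy-8-oxo derivative of 14 | CC(=O)OCC1=C2/C(=C\[C@@]3(C)CC[C@](O[Si](C)(C)C(C)(C)C)(O3)[C@H](C)CC2=O)OC1=O | intermediate
18 | (8S)-13-acetoxy-8-hydroxy derivative of 14 | CC(=O)OCC1=C2/C(=C\[C@@]3(C)CC[C@](O[Si](C)(C)C(C)(C)C)(O3)[C@H](C)C[C@@H]2O)OC1=O | intermediate
19 | (tert-butyldimethylsilyloxy)acetaldehyde | O=CCO[Si](C)(C)C(C)(C)C | starting material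
20 | ethyl 2-(triphenylphosphoranylidene)propanoate | CCOC(=O)C(C)=P(c1ccccc1)(c1ccccc1)c1ccccc1 | starting material
21 | ethyl (E)-4-(tert-butyldimethylsilyloxy)-2-methylbut-2-enoate | CCOC(=O)/C(C)=C/CO[Si](C)(C)C(C)(C)C | intermediate
22 | (E)-4-(tert-butyldimethylsilyloxy)-2-methylbut-2-enoic acid | OC(=O)/C(C)=C/CO[Si](C)(C)C(C)(C)C | intermediate
23 | mixed anhydride of 22 with 2,4,6-trichlorobenzoic acid | O=C(OC(=O)c1c(Cl)cc(Cl)cc1Cl)/C(C)=C/CO[Si](C)(C)C(C)(C)C | intermediate (not isolated)
24 | target with the C1 hydroxyl and the side-chain hydroxyl as tert-butyldimethylsilyl ethers | CC(=O)OCC1=C2/C(=C\[C@@]3(C)CC[C@](O[Si](C)(C)C(C)(C)C)(O3)[C@H](C)C[C@@H]2OC(=O)/C(C)=C/CO[Si](C)(C)C(C)(C)C)OC1=O | intermediate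
25 | CNP0154520.1, (1S,4R,8S,10R,5E)-13-acetoxy-1-hydroxy-8-[(E)-4-hydroxy-2-methylbut-2-enoyloxy]-1,4-epoxygermacra-5,7(11)-dien-12,6-olide | CC(=O)OCC1=C2/C(=C\[C@@]3(C)CC[C@](O)(O3)[C@H](C)C[C@@H]2OC(=O)/C(C)=C/CO)OC1=O | target

**Totals**
Total step count: 17. Longest linear sequence: 15 steps (steps 1–13, 16 and 17).

**Steps most likely to fail**

Step 5. Hydride abstraction may be misdirected: loss of a C5 hydrogen instead of H-1 would only return the 5,7(11)-diene 5 (recyclable but not advancing), and the quinone may add to the ketene acetal instead of dehydrogenating it. Fallback from 7: bromination of the γ-carbon C6 with N-bromosuccinimide (THF, −78 °C) gives 2-(trimethylsilyl)ethyl 6-bromo-4-hydroxyamorph-7(11)-en-12-oate F1. Dehydrobromination with Li2CO3/LiBr in DMF at 100 °C, conditions under which allylic bromide and dienes equilibrate, is expected to settle on the tetrasubstituted ring-fusion diene and so returns to 8 by thermodynamic instead of kinetic selection.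

Step 10. Radical hydrogen abstraction may be unselective, and peroxyl radicals may attack the exocyclic enol-ether alkene. Fallback from 14: LiN(SiMe3)2 (THF, −78 °C) removes a C8 hydrogen, the only position that gives a lactone-stabilised dienolate, and PhSeBr traps it at C11 to give the 11-phenylseleno-7(8)-ene lactone F2. Oxidation with H2O2/pyridine and [2,3]-sigmatropic shift of the allylic selenoxide place oxygen on C8 and restore C7=C11, giving the 8-hydroxy lactone F3 (either epimer serves). Dess–Martin periodinane then returns to 15.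

Step 4. Hydride delivery may be slow or turn to the ester carbonyl, because the δ-carbon C5 is flanked by the quaternary C4. Fallback from 5: 1,4-addition of hydrogen across the s-cis diene (C5 and C11) with Cr(CO)3(C10H8) (tricarbonyl(naphthalene)chromium) under H2 in acetone gives 2-(trimethylsilyl)ethyl 4-hydroxyamorph-6-en-12-oate F4. Deprotonation at C11, its only acidic C–H, with LiN(i-Pr)2 (2.2 equiv) and O-silylation with t-BuMe2SiCl/DMPU returns to 7.

**Further compounds**
F1 | step 5 | 2-(trimethylsilyl)ethyl 6-bromo-4-hydroxyamorph-7(11)-en-12-oate (bromine drawn syn to H-1; the C6 configuration is lost in the elimination) | CC(C(=O)OCC[Si](C)(C)C)=C1CC[C@@H](C)[C@@H]2CC[C@@](C)(O)C[C@]12Br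
F2 | step 10 | 11-phenylseleno-7(8)-ene lactone from 14 (C11 configuration and C7=C8 geometry not defined) | CC1([Se]c2ccccc2)C(=O)O/C3=C/[C@@]4(C)CC[C@](O[Si](C)(C)C(C)(C)C)(O4)[C@H](C)CC=C13
F3 | step 10 | 8-hydroxy derivative of 14 (C8 configuration not defined) | CC1=C2/C(=C\[C@@]3(C)CC[C@](O[Si](C)(C)C(C)(C)C)(O3)[C@H](C)CC2O)OC1=O
F4 | step 4 | 2-(trimethylsilyl)ethyl (1S,4R,10R)-4-hydroxyamorph-6-en-12-oate (C11 configuration not defined) | CC(C(=O)OCC[Si](C)(C)C)C1=C2C[C@](C)(O)CC[C@H]2[C@H](C)CC1
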